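**Plan**

Flavanone numbering is used; unprimed locants belong to the 4-methoxyphenyl half and doubly primed ones to the 4-hydroxyphenyl half. The target is (2S,3S,2''S,3''S), with both rings C 2,3-cis.

- Retrosynthesis: after the five benzyl ethers, O1–C2 and O1''–C2'' are cut together. In each ring C the ether oxygen O1 lies β to the C4 ketone (O1–C2–C3–C4=O), so both bonds open by retro-oxa-Michael reaction to a 2,3-diaroylbuta-1,3-diene that already holds C3–C3''.
- Next the two aryl–C4 bonds are cut (aryllithium plus dialdehyde), then the two arylidene C=C bonds (two Stobbe condensations on diethyl succinate).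
- Forward: the succinate chain gains the 4-methoxybenzylidene, then the 4-(benzyloxy)benzylidene group; rings A and A'' are attached as aryl ketones; rings C and C'' close together in one operation; hydrogenolysis ends the route.
- Stereochemistry: all four centres arise in the double ring closure, C2 and C2'' from the chiral thiourea, C3 and C3'' from protonation of each enol anti to its new aryl group.

Key step: step 11

Assumption: the pseudoenantiomer of the cinchona thiourea is chosen so that the rings close in the (2S,2''S) sense.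

**Route**

Step 1
Reactants: 1 diethyl succinate; 2 4-methoxybenzaldehyde
Product: 4 (E)-3-(ethoxycarbonyl)-4-(4-methoxyphenyl)but-3-enoic acid, via paraconate lactone 3 (not isolated)
Conditions: KOt-Bu, t-BuOH, reflux; then aq. HCl
Reagents that add atoms: none
Why: Stobbe condensation, in which the succinate enolate adds to the aldehyde, the alkoxide lactonises onto the distal ester to give 3 and base-induced E1cB opening delivers the half-ester with the aryl group trans to the ester (E), carboxylate formation driving the sequence.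

Step 2
Reactants: 4 (E)-3-(ethoxycarbonyl)-4-(4-methoxyphenyl)but-3-enoic acid
Product: 5 diethyl (E)-2-(4-methoxybenzylidene)succinate
Conditions: EtOH, H2SO4 (cat.), reflux
Reagents that add atoms: ethanol, CCO
Why: Fischer esterification of the unconjugated acid restores a succinate diester with one free CH2 for the second condensation, and the alkene is untouched.

Step 3
Reactants: 5 diethyl (E)-2-(4-methoxybenzylidene)succinate; 6 4-(benzyloxy)benzaldehyde
Product: 8 (2E,3E)-4-[4-(benzyloxy)phenyl]-3-(ethoxycarbonyl)-2-(4-methoxybenzylidene)but-3-enoic acid, via arylidene paraconate lactone 7 (not isolated)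
Conditions: KOt-Bu, t-BuOH, reflux; then aq. HCl
Reagents that add atoms: none
Why: Second Stobbe condensation at the only remaining CH2, in which lactonisation onto the conjugated ester and E1cB opening of 7 place the new aryl group trans to its ester and should give the (E,E)-diene half-ester.

Step 4
Reactants: 8 (2E,3E)-4-[4-(benzyloxy)phenyl]-3-(ethoxycarbonyl)-2-(4-methoxybenzylidene)but-3-enoic acid
Product: 9 diethyl (2E,3E)-2-[4-(benzyloxy)benzylidene]-3-(4-methoxybenzylidene)succinate
Conditions: EtI, K2CO3, DMF, rt
Reagents that add atoms: iodoethane, CCI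
Why: SN2 O-alkylation of the hindered conjugated carboxylate under mild base gives the symmetric diester without acid or heat that could scramble the alkene geometry.

Step 5
Reactants: 9 diethyl (2E,3E)-2-[4-(benzyloxy)benzylidene]-3-(4-methoxybenzylidene)succinate
Product: 10 (2E,3E)-2-[4-(benzyloxy)benzylidene]-3-(4-methoxybenzylidene)butane-1,4-diol
Conditions: i-Bu2AlH (excess), CH2Cl2, −78 → 0 °C; aq. KNaC4H4O6
Reagents that add atoms: none
Why: 1,2-Reduction of both conjugated esters by the aluminium hydride stops at the allylic alcohols at low temperature and leaves the alkenes and aryl ethers alone.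

Step 6
Reactants: 10 (2E,3E)-2-[4-(benzyloxy)benzylidene]-3-(4-methoxybenzylidene)butane-1,4-diol
Product: 11 (2E,3E)-2-[4-(benzyloxy)benzylidene]-3-(4-methoxybenzylidene)succinaldehyde
Conditions: (COCl)2, DMSO, CH2Cl2, −78 °C; then Et3N, −78 → 0 °C
Reagents that add atoms: none
Why: Swern oxidation activates both hydroxyl groups as alkoxysulfonium ions before base is added, so no hydroxy aldehyde is present to close to a lactol and be over-oxidised to a lactone.

Step 7
Reactants: 12 3,5-bis(benzyloxy)phenol
Product: 13 1,3-bis(benzyloxy)-5-(methoxymethoxy)benzene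
Conditions: MOMCl, i-Pr2NEt, CH2Cl2, 0 °C → rt
Reagents that add atoms: chloromethyl methyl ether, COCCl
Why: O-Alkylation of the phenol installs a methoxymethyl acetal that serves both as the ortho-directing group for lithiation and as the mask of the oxygen that later closes ring C.

Step 8
Reactants: 13 1,3-bis(benzyloxy)-5-(methoxymethoxy)benzene; 11 (2E,3E)-2-[4-(benzyloxy)benzylidene]-3-(4-methoxybenzylidene)succinaldehyde
Product: 15 (2E,3E)-2-[4-(benzyloxy)benzylidene]-1,4-bis[2,4-bis(benzyloxy)-6-(methoxymethoxy)phenyl]-3-(4-methoxybenzylidene)butane-1,4-diol (mixture of carbinol diastereomers), via aryllithium 14 (not isolated)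
Conditions: 13 (3 equiv), n-BuLi, THF, 0 °C; then 11 added at −78 °C, → −40 °C; aq. NH4Cl
Reagents that add atoms: none
Why: Directed ortho-metalation occurs at the carbon between the methoxymethoxy group (the stronger director, two equivalent sites) and a benzyloxy group, and the aryllithium adds 1,2 to both enal carbonyls when the dialdehyde meets it in excess, the new carbinol centres being erased in the next step.

Step 9
Reactants: 15 (2E,3E)-2-[4-(benzyloxy)benzylidene]-1,4-bis[2,4-bis(benzyloxy)-6-(methoxymethoxy)phenyl]-3-(4-methoxybenzylidene)butane-1,4-diol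
Product: 16 (2E,3E)-2-[4-(benzyloxy)benzylidene]-1,4-bis[2,4-bis(benzyloxy)-6-(methoxymethoxy)phenyl]-3-(4-methoxybenzylidene)butane-1,4-dione
Conditions: Dess–Martin periodinane, NaHCO3, CH2Cl2, 0 °C → rt
Reagents that add atoms: none
Why: Dess–Martin oxidation of the two benzylic, allylic secondary alcohols is fast, and the bicarbonate buffer protects the easily ionised carbinols and the acetals from the acetic acid released.

Step 10
Reactants: 16 (2E,3E)-2-[4-(benzyloxy)benzylidene]-1,4-bis[2,4-bis(benzyloxy)-6-(methoxymethoxy)phenyl]-3-(4-methoxybenzylidene)butane-1,4-dione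
Product: 17 (2E,3E)-2-[4-(benzyloxy)benzylidene]-1,4-bis[2,4-bis(benzyloxy)-6-hydroxyphenyl]-3-(4-methoxybenzylidene)butane-1,4-dione
Conditions: HCl (3 M aq., cat.), MeOH/THF, rt
Reagents that add atoms: none
Why: Acid-catalysed acetal exchange with methanol removes only the two methoxymethyl groups, and the freed phenols, held in hydrogen bonds to the ketones, are expected not to cyclise in dilute acid at ambient temperature.

Step 11
Reactants: 17 (2E,3E)-2-[4-(benzyloxy)benzylidene]-1,4-bis[2,4-bis(benzyloxy)-6-hydroxyphenyl]-3-(4-methoxybenzylidene)butane-1,4-dione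
Product: 19 penta-O-benzyl sikokianin A, (2S,3S,2''S,3''S)-5,5'',7,7''-tetrakis(benzyloxy)-2''-[4-(benzyloxy)phenyl]-2-(4-methoxyphenyl)-3,3''-bichroman-4,4''-dione, via monocyclised flavanone 18 (not isolated)
Conditions: 9-epi-quinine- or 9-epi-quinidine-derived N-[3,5-bis(trifluoromethyl)phenyl]thiourea (20 mol %, used as whichever pseudoenantiomer delivers 2S,2''S), toluene, −25 °C; cold filtration through silica
Reagents that add atoms: none
Why: The quinuclidine nitrogen of the catalyst deprotonates an ortho phenol while the thiourea N–H bonds bind the neighbouring enone carbonyl, the phenoxide adds to the arylidene carbon (oxa-Michael addition) and the resulting enol is protonated at C3, after which the same events repeat on the second enone of 18. The closest known reaction is the cinchona-thiourea-catalysed enantioselective cyclisation of 2'-hydroxychalcones and their α-substituted analogues to flavanones. Ring C (O1, C2, C3, C4, C4a, C8a) and its counterpart ring C'' each close in the 6-endo-trig mode, the phenol oxygen attacking C2 or C2''. C2 and C2'' are set by the catalyst, which should expose the same face of both E-arylidene carbons, so that an error in one closure ends mainly in the separable (2S,3S,2''R,3''R) diastereomer and not in the enantiomer; C3 and C3'' are set by the substrate, because each enol holds its new C2 aryl group pseudoaxial to avoid allylic strain with the bulky C3 substituent and is protonated on the opposite face, which gives the 2,3-cis ring. The step needs kinetic control (no retro-oxa-Michael opening, no epimerisation at C3 to the 2,3-trans ring) and attack by the phenol, not by the enol oxygen of 18: low temperature, the non-polar solvent and the weak amine base serve the first, and the second is secured because the enol oxygen could reach C2'' only through a disfavoured 5-endo-trig closure while the twisted 2,3-disubstituted diene keeps the two enones electronically independent.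

Step 12
Reactants: 19 penta-O-benzyl sikokianin A
Product: 20 sikokianin A, (2S,3S,2''S,3''S)-5,5'',7,7''-tetrahydroxy-2''-(4-hydroxyphenyl)-2-(4-methoxyphenyl)-3,3''-bichroman-4,4''-dione
Conditions: H2 (1 atm), Pd/C, EtOAc/THF, rt
Reagents that add atoms: none
Why: Catalytic hydrogenolysis cleaves the five aryl benzyl ethers under neutral conditions, so neither the enolisable C3 centres nor the retro-Michael-prone C2 centres can equilibrate, and the ring C ether bonds and the chelated ketones should react far more slowly than the O-benzyl groups.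

**Compound list**

1 | diethyl succinate | CCOC(=O)CCC(=O)OCC | starting material
2 | 4-methoxybenzaldehyde | COc1ccc(C=O)cc1 | starting material
3 | ethyl 2-(4-methoxyphenyl)-5-oxotetrahydrofuran-3-carboxylate (paraconate lactone, diastereomer mixture, not isolated) | CCOC(=O)C1CC(=O)OC1c1ccc(OC)cc1 | intermediate
4 | (E)-3-(ethoxycarbonyl)-4-(4-methoxyphenyl)but-3-enoic acid | COc1ccc(/C=C(\CC(=O)O)C(=O)OCC)cc1 | intermediate
5 | diethyl (E)-2-(4-methoxybenzylidene)succinate | COc1ccc(/C=C(\CC(=O)OCC)C(=O)OCC)cc1 | intermediate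
6 | 4-(benzyloxy)benzaldehyde | O=Cc1ccc(OCc2ccccc2)cc1 | starting material
7 | ethyl (E)-2-[4-(benzyloxy)phenyl]-4-(4-methoxybenzylidene)-5-oxotetrahydrofuran-3-carboxylate (diastereomer mixture, not isolated) | CCOC(=O)C1C(c2ccc(OCc3ccccc3)cc2)OC(=O)/C1=C/c1ccc(OC)cc1 | intermediate
8 | (2E,3E)-4-[4-(benzyloxy)phenyl]-3-(ethoxycarbonyl)-2-(4-methoxybenzylidene)but-3-enoic acid | COc1ccc(/C=C(/C(=O)O)C(=C/c2ccc(OCc3ccccc3)cc2)\C(=O)OCC)cc1 | intermediate
9 | diethyl (2E,3E)-2-[4-(benzyloxy)benzylidene]-3-(4-methoxybenzylidene)succinate | COc1ccc(/C=C(/C(=O)OCC)C(=C/c2ccc(OCc3ccccc3)cc2)\C(=O)OCC)cc1 | intermediate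
10 | (2E,3E)-2-[4-(benzyloxy)benzylidene]-3-(4-methoxybenzylidene)butane-1,4-diol | COc1ccc(/C=C(/CO)C(=C/c2ccc(OCc3ccccc3)cc2)\CO)cc1 | intermediate
11 | (2E,3E)-2-[4-(benzyloxy)benzylidene]-3-(4-methoxybenzylidene)succinaldehyde | COc1ccc(/C=C(/C=O)C(=C/c2ccc(OCc3ccccc3)cc2)\C=O)cc1 | intermediate
12 | 3,5-bis(benzyloxy)phenol | Oc1cc(OCc2ccccc2)cc(OCc2ccccc2)c1 | starting material
13 | 1,3-bis(benzyloxy)-5-(methoxymethoxy)benzene | COCOc1cc(OCc2ccccc2)cc(OCc2ccccc2)c1 | intermediate
14 | [2,4-bis(benzyloxy)-6-(methoxymethoxy)phenyl]lithium (not isolated) | [Li]c1c(OCOC)cc(OCc2ccccc2)cc1OCc1ccccc1 | intermediate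
15 | (2E,3E)-2-[4-(benzyloxy)benzylidene]-1,4-bis[2,4-bis(benzyloxy)-6-(methoxymethoxy)phenyl]-3-(4-methoxybenzylidene)butane-1,4-diol (carbinol diastereomers) | COc1ccc(/C=C(/C(O)c2c(OCOC)cc(OCc3ccccc3)cc2OCc2ccccc2)C(=C/c2ccc(OCc3ccccc3)cc2)\C(O)c2c(OCOC)cc(OCc3ccccc3)cc2OCc2ccccc2)cc1 | intermediate
16 | (2E,3E)-2-[4-(benzyloxy)benzylidene]-1,4-bis[2,4-bis(benzyloxy)-6-(methoxymethoxy)phenyl]-3-(4-methoxybenzylidene)butane-1,4-dione | COc1ccc(/C=C(/C(=O)c2c(OCOC)cc(OCc3ccccc3)cc2OCc2ccccc2)C(=C/c2ccc(OCc3ccccc3)cc2)\C(=O)c2c(OCOC)cc(OCc3ccccc3)cc2OCc2ccccc2)cc1 | intermediate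
17 | (2E,3E)-2-[4-(benzyloxy)benzylidene]-1,4-bis[2,4-bis(benzyloxy)-6-hydroxyphenyl]-3-(4-methoxybenzylidene)butane-1,4-dione | COc1ccc(/C=C(/C(=O)c2c(O)cc(OCc3ccccc3)cc2OCc2ccccc2)C(=C/c2ccc(OCc3ccccc3)cc2)\C(=O)c2c(O)cc(OCc3ccccc3)cc2OCc2ccccc2)cc1 | intermediate
18 | (2S,3S)-5,7-bis(benzyloxy)-3-{(E)-1-[4-(benzyloxy)phenyl]-3-[2,4-bis(benzyloxy)-6-hydroxyphenyl]-3-oxoprop-1-en-2-yl}-2-(4-methoxyphenyl)chroman-4-one (drawn with the methoxyphenyl half closed first, not isolated) | COc1ccc([C@H]2Oc3cc(OCc4ccccc4)cc(OCc4ccccc4)c3C(=O)[C@H]2C(=C/c2ccc(OCc3ccccc3)cc2)\C(=O)c2c(O)cc(OCc3ccccc3)cc2OCc2ccccc2)cc1 | intermediate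
19 | penta-O-benzyl sikokianin A, (2S,3S,2''S,3''S)-5,5'',7,7''-tetrakis(benzyloxy)-2''-[4-(benzyloxy)phenyl]-2-(4-methoxyphenyl)-3,3''-bichroman-4,4''-dione | COc1ccc([C@H]2Oc3cc(OCc4ccccc4)cc(OCc4ccccc4)c3C(=O)[C@H]2[C@@H]2C(=O)c3c(OCc4ccccc4)cc(OCc4ccccc4)cc3O[C@@H]2c2ccc(OCc3ccccc3)cc2)cc1 | intermediate
20 | sikokianin A, (2S,3S,2''S,3''S)-5,5'',7,7''-tetrahydroxy-2''-(4-hydroxyphenyl)-2-(4-methoxyphenyl)-3,3''-bichroman-4,4''-dione | COc1ccc([C@H]2Oc3cc(O)cc(O)c3C(=O)[C@H]2[C@@H]2C(=O)c3c(O)cc(O)cc3O[C@@H]2c2ccc(O)cc2)cc1 | target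

**Step count and risks**

Total: 12 steps. Longest linear sequence: 11 steps (steps 1–6 and 8–12, from diethyl succinate); step 7 is a one-step side branch.

Steps most likely to fail:

1. Step 11. Kinetic control may be lost: the amine may reopen ring C by retro-oxa-Michael reaction or epimerise C3 and C3'', so that 2,3-trans rings build up, and facial discrimination at the second closure may be weak. The fallback separates the two kinds of stereocontrol. Setting out from 17, the closure would be run with the same thiourea at ambient temperature until C3 and C3'' have equilibrated, which should give the all-trans (2S,3R,2''S,3''R)-penta-O-benzyl biflavanone F1, purified by crystallisation. Its two C3 centres would then be inverted by contra-thermodynamic enolate protonation: LiN(SiMe3)2 in THF at −78 °C should give the dilithium bis-enolate F2, which is quenched at −78 °C with a bulky proton source such as 2,6-di-tert-butyl-4-methylphenol. The proton should enter anti to each pseudoaxial C2 aryl group, and the route is rejoined at 19.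

2. Step 8. The first lithium alkoxide may close onto the neighbouring aldehyde as a lactolate and hold back the second addition, giving mono-adducts. The fallback avoids the dialdehyde and the later oxidation. Setting out from 9, treatment with MeNH(OMe)·HCl and i-PrMgCl in THF at −20 °C should give the bis(N-methoxy-N-methylamide) (2E,3E)-2-[4-(benzyloxy)benzylidene]-N1,N4-dimethoxy-3-(4-methoxybenzylidene)-N1,N4-dimethylsuccinamide F3. Its two chelated tetrahedral adducts with aryllithium 14 cannot interact and collapse on work-up to the diketone, so the route is rejoined at 16 without 10, 11 and 15.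

3. Step 3. Under hot alkoxide either arylidene may scramble between E and Z, and the aldehyde may be lost to self-reactions, which would give mixed diene geometries. The fallback replaces the Stobbe sequence by a low-temperature aldol addition followed by a separate elimination. Setting out from 5, deprotonation with LiN(i-Pr)2 in THF at −78 °C and addition of 6, with a cold quench, should give the aldol diethyl 2-{[4-(benzyloxy)phenyl](hydroxy)methyl}-3-[(E)-4-methoxybenzylidene]succinate F4. Acetylation (Ac2O, DMAP, Et3N) would give the acetate F5, and DBU in CH2Cl2 should induce E1cB loss of acetic acid with the aryl group trans to the ester, rejoining the route at 9 without 8.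

**Further compounds**

F1 | step 11 | (2S,3R,2''S,3''R)-5,5'',7,7''-tetrakis(benzyloxy)-2''-[4-(benzyloxy)phenyl]-2-(4-methoxyphenyl)-3,3''-bichroman-4,4''-dione (all-trans isomer of 19) | COc1ccc([C@H]2Oc3cc(OCc4ccccc4)cc(OCc4ccccc4)c3C(=O)[C@@H]2[C@H]2C(=O)c3c(OCc4ccccc4)cc(OCc4ccccc4)cc3O[C@@H]2c2ccc(OCc3ccccc3)cc2)cc1
F2 | step 11 | dilithium (2R,2''R)-bis-enolate of F1 | COc1ccc([C@H]2Oc3cc(OCc4ccccc4)cc(OCc4ccccc4)c3C(O[Li])=C2C2=C(O[Li])c3c(OCc4ccccc4)cc(OCc4ccccc4)cc3O[C@@H]2c2ccc(OCc3ccccc3)cc2)cc1
F3 | step 8 | (2E,3E)-2-[4-(benzyloxy)benzylidene]-N1,N4-dimethoxy-3-(4-methoxybenzylidene)-N1,N4-dimethylsuccinamide | COc1ccc(/C=C(/C(=O)N(C)OC)C(=C/c2ccc(OCc3ccccc3)cc2)\C(=O)N(C)OC)cc1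
F4 | step 3 | diethyl 2-{[4-(benzyloxy)phenyl](hydroxy)methyl}-3-[(E)-4-methoxybenzylidene]succinate (diastereomer mixture) | COc1ccc(/C=C(/C(=O)OCC)C(C(=O)OCC)C(O)c2ccc(OCc3ccccc3)cc2)cc1
F5 | step 3 | diethyl 2-{(acetyloxy)[4-(benzyloxy)phenyl]methyl}-3-[(E)-4-methoxybenzylidene]succinate (diastereomer mixture) | COc1ccc(/C=C(/C(=O)OCC)C(C(=O)OCC)C(OC(C)=O)c2ccc(OCc3ccccc3)cc2)cc1
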